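Atom numbering used in the discussion: ring carbons C1 (quaternary, methyl and vinyl), C2 (isopropenyl), C3, C4 (side chain), C5, C6; chain carbons C7 (alkene carbon on the ring), C8 (=CH), C9 (CH2), C10 (secondary carbinol), C11 (tertiary carbinol), C12 (acetoxymethyl carbon). Compound names use their own IUPAC locants.

## Analysis of the target

The target is a lobane-type diterpenoid monoacetate: a cyclohexane with a quaternary C1 (methyl, vinyl), an isopropenyl group on C2 and, on C4, the chain C7(=C8H–C9H2–C10H(OH)–C11(CH3)2OH)–C12H2OAc. The ring stereocentres are 1R, 2R and 4S: methyl, isopropenyl and the C4 chain lie on one face and vinyl on the other, so in the chair only the methyl group is axial. The fourth stereocentre, C10 (S), is acyclic and four bonds from C4, so the ring cannot control it. The C7=C8 alkene is trisubstituted and Z, with C12 cis to C9. Sensitive groups are the vinyl/isopropenyl 1,5-diene (no hydrogenation, no strong protic or Lewis acid, no long heating), the primary allylic acetate (ionisation, hydrolysis, acyl shift) and the secondary/tertiary diol. The difficulty is that three unrelated problems meet: a stereotriad with a quaternary centre, a remote carbinol, and a trisubstituted alkene in the geometry that olefination of an α-branched ester does not deliver cleanly. The plan rests on one feature: C12, C7, C8, C9, C10 and the oxygen on C10 are six atoms that, with C12 at the acid level, form a 3-substituted 5,6-dihydropyran-2-one. In that ring C12 and C9 can only be cis, and reduction opens it to the Z-ene-1,5-diol.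

## Retrosynthetic reasoning

25 to 24 to 23. The acetyl C–O bond at C12 and the Si–O bond at C11 are cut last, because the allylic acetate is the most fragile group. The C11 oxygen has to be masked anyway, since the aldehyde that brings it in cannot carry a free α-hydroxyl. Keeping the mask through the acetylation leaves only a primary allylic and a hindered secondary hydroxyl to tell apart in 23.

23 to 21. Joining O10 to C12 at the acid oxidation level turns the Z-ene-1,5-diol 23 into lactone 21. No skeletal bond is cut, but the alkene geometry changes from something to be selected into something the ring dictates. The forward reaction must reduce the conjugated lactone twice in the 1,2-sense without touching the alkene.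

21 to 16 and 19. The bonds cut are C9–C10 and O10–C12. C9–C10 is chosen because its formation creates C10 under catalyst control while the C7=C8 alkene arises by transposition of a dienolate, and because both fragments are simple. Cutting C7=C8 instead would bring back the geometry problem. The forward reaction must attack through the γ-carbon C9, choose one face of aldehyde 19, and run through a cisoid dienolate so that the aldolate can close onto C12.

19 to 18 to 17. The aldehyde comes from the commercial hydroxy ester 17 by silylation and partial reduction; no C–C bond is made.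

16 to 14 to 12 and 13. Dienolate 16 is the O-silyl derivative of the conjugated ester 14, formed by removing a C9 hydrogen. Neither the alkene geometry of 14 nor the ketene acetal geometry of 16 matters, so 14 can be made by an unselective olefination, cutting C7=C8 to phosphonate 12 and the two-carbon aldehyde 13.

12 to 11 to 9 and 10. The C4–H bond is cut next: hydride adds to ring C4 of the doubly activated alkylidene 11, and the C4=C7 bond of 11 is cut to ketone 9 and phosphonoacetate 10. C4 is the one ring stereocentre that ring construction does not set. Its chain must be cis to the isopropenyl group, that is equatorial, which is the outcome of axial attack by a small nucleophile. The phosphonate that activates the alkene for hydride is then used to make C7=C8, so it is not an extra group.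

9 to 8 to 7 to 5 to 4. These are functional-group changes on a cycloadduct. The isopropenyl group comes from an ester through a tertiary alcohol, the vinyl group from a formyl group, and the C4 carbonyl stays masked as a silyl enol ether until both are in place.

4 to 2 and 3; 2 to 1. Cutting C2–C3 and C1–C6 gives diene 2 and enal ester 3. The E-geometry of 3 becomes the cis relation of methyl and ester (later isopropenyl), the para orientation puts the masked carbonyl on C4, and a chiral Lewis acid sets C1 and C2 together. Diene 2 is the silyl enol ether of enone 1.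

## Alternatives that were turned down

Alternative 1: The ring is cut at C2–C3 and C1–C6 and the enantioselective Diels–Alder reaction is made the key step. A chiral boron Lewis acid activates the formyl group of the enal ester and the 2-silyloxydiene adds to give A1. In its favour, the quaternary C1 and C2 are set in one catalytic step from commercial materials and the C4 carbonyl is latent in the enol ether. Against it, as a strategy it answers only the easier half of the target. The Z-trisubstituted alkene and C10 would have to be solved separately, for example by a Z-selective olefination of an α-branched phosphonate (uncertain) plus a second asymmetric reaction. On the ring it is exactly as strong as the chosen plan, because A1 is compound 4 and this cycloaddition opens the chosen route. What the chosen strategy adds is one step that settles the alkene geometry and C10 together, and it places the key step there.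

Alternative 2: The ring is cut at C4–C5 and C3–C4. The β-keto ester A4 is alkylated twice by the diiodide A3 with a carbonate base to give A2, closing the ring by 6-exo-tet displacement. In its favour, C4 arrives already carrying C7 (as a ketone) and C12 (as a protected hydroxymethyl), and the C1/C2 diad is fixed before the ring exists. Against it, A3 is an acyclic vicinal quaternary/tertiary diad that needs its own multistep asymmetric synthesis. One of its iodides is β-branched next to the quaternary carbon, so O-alkylation and elimination compete. C4 must be decarboxylated afterwards, and the C7 ketone still has to be olefinated to a Z-alkene with no geometric control, with C10 unsolved. It is stronger on one point: after decarboxylation C4 is α to a ketone and can be equilibrated to the equatorial isomer, whereas the chosen route relies on kinetic hydride delivery in step 8. In its place the chosen strategy offers a much shorter ring synthesis and a key step that removes the alkene and C10 problems.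

Alternative 3: The C1–C2 bond is cut, and heating the ten-membered (E,E)-diene A6 gives A5 by a Cope rearrangement through a chair-chair transition state. In its favour, all three ring stereocentres come at once from two alkene geometries and one stereocentre, so C4 needs no separate step; on this point it is stronger than the chosen route. Against it, an enantiopure ten-membered (E,E)-diene is harder to make than the six-membered ring it delivers, and the transfer of chirality depends on the conformation of a flexible medium ring. The ester of A5 still needs two C–C bonds, the Z-alkene and C10. The chosen strategy is far better in step economy and addresses the side chain, which this alternative does not.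

Key step: step 13

Assumption: the catalyst antipodes written in step 2 ((R)-prolinol series) and step 13 ((S)-Tol-BINAP) follow the usual facial models; both antipodes of each are available, so a reversed sense on these substrates would be met by the mirror-image catalyst with nothing else changed.

## Route

Step 1
Reactants: 1 but-3-en-2-one
Product: 2 (buta-1,3-dien-2-yloxy)tri(propan-2-yl)silane
Conditions: i-Pr3SiOTf, Et3N, CH2Cl2, 0 °C to rt
Reagents that add atoms: triisopropylsilyl trifluoromethanesulfonate, CC(C)[Si](C(C)C)(C(C)C)OS(=O)(=O)C(F)(F)F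
Why: Soft enolisation of the enone by the silyl triflate/amine pair gives the 2-silyloxydiene (silyl enol ether formation); the bulky silyl group is chosen because it should survive the acidic catalyst of step 2 and the basic steps 3 and 4.

Step 2
Reactants: 2 (buta-1,3-dien-2-yloxy)tri(propan-2-yl)silane; 3 ethyl (E)-3-methyl-4-oxobut-2-enoate
Product: 4 ethyl (1S,2S)-2-formyl-2-methyl-5-{[tri(propan-2-yl)silyl]oxy}cyclohex-4-ene-1-carboxylate
Conditions: oxazaborolidinium triflimide [(R)-B-(o-tolyl)oxazaborolidine from (R)-α,α-diphenylprolinol, C24H24BNO, protonated by HN(SO2CF3)2] (20 mol%), CH2Cl2, −78 to −40 °C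
Reagents that add atoms: none
Why: Enantioselective Diels–Alder reaction: the boron cation binds the formyl group of 3, the nucleophilic CH2 terminus next to the silyloxy carbon of 2 bonds to the enal β-carbon (the one bearing the ester), so the silyloxy carbon ends para to the new quaternary carbon, and the E-geometry of 3 is carried over as methyl cis to ester. An aryl group of the catalyst shields one enal face and so sets ring C1 and C2 together; the diene termini are unsubstituted, so no endo/exo question arises.

Step 3
Reactants: 4 ethyl (1S,2S)-2-formyl-2-methyl-5-{[tri(propan-2-yl)silyl]oxy}cyclohex-4-ene-1-carboxylate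
Product: 5 ethyl (1S,2R)-2-ethenyl-2-methyl-5-{[tri(propan-2-yl)silyl]oxy}cyclohex-4-ene-1-carboxylate
Conditions: Ph3PCH3Br, KN(SiMe3)2 (slightly less than the salt), THF, 0 °C to rt
Reagents that add atoms: methyltriphenylphosphonium bromide, C[P+](c1ccccc1)(c1ccccc1)c1ccccc1.[Br-]
Why: Wittig methylenation of the neopentyl-type aldehyde; with no excess amide base the ylide should not remove the ester α-hydrogen, and the silyl enol ether is inert to it.

Step 4
Reactants: 5 ethyl (1S,2R)-2-ethenyl-2-methyl-5-{[tri(propan-2-yl)silyl]oxy}cyclohex-4-ene-1-carboxylate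
Product: 7 2-[(1S,2R)-2-ethenyl-2-methyl-5-{[tri(propan-2-yl)silyl]oxy}cyclohex-4-en-1-yl]propan-2-ol, via methyl ketone 6 (not isolated)
Conditions: MeMgBr (4 equiv), anhydrous CeCl3, THF, −78 to 0 °C; aq. NH4Cl
Reagents that add atoms: methylmagnesium bromide, C[Mg]Br
Why: Double Grignard addition to the ester through ketone 6; CeCl3 keeps the reagent nucleophilic rather than basic, so the α-stereocentre of 6 should not be enolised, and the hindered silyl enol ether is not cleaved.

Step 5
Reactants: 7 2-[(1S,2R)-2-ethenyl-2-methyl-5-{[tri(propan-2-yl)silyl]oxy}cyclohex-4-en-1-yl]propan-2-ol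
Product: 8 {[(4R,5R)-4-ethenyl-4-methyl-5-(prop-1-en-2-yl)cyclohex-1-en-1-yl]oxy}tri(propan-2-yl)silane
Conditions: Burgess reagent (Et3N+SO2N−CO2Me), toluene, 60 °C
Reagents that add atoms: none
Why: Syn-elimination through the sulfamate ester (Burgess dehydration); six methyl hydrogens compete with one ring hydrogen whose loss would give a tetrasubstituted alkene pressed against the quaternary carbon, so the isopropenyl isomer should prevail. The neutral conditions spare the enol ether and avoid a free cation next to the vinyl group.

Step 6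
Reactants: 8 {[(4R,5R)-4-ethenyl-4-methyl-5-(prop-1-en-2-yl)cyclohex-1-en-1-yl]oxy}tri(propan-2-yl)silane
Product: 9 (3R,4R)-4-ethenyl-4-methyl-3-(prop-1-en-2-yl)cyclohexan-1-one
Conditions: Bu4NF, AcOH, THF, 0 °C
Reagents that add atoms: none
Why: Fluoride cleaves the Si–O bond and acetic acid protonates the enolate at once (desilylation of a silyl enol ether), so no aldol chemistry follows; the ring stereocentres are β and γ to the carbonyl and cannot epimerise.

Step 7
Reactants: 9 (3R,4R)-4-ethenyl-4-methyl-3-(prop-1-en-2-yl)cyclohexan-1-one; 10 trimethyl phosphonoacetate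
Product: 11 methyl 2-(dimethoxyphosphoryl)-2-[(3R,4R)-4-ethenyl-4-methyl-3-(prop-1-en-2-yl)cyclohexylidene]acetate (E/Z mixture)
Conditions: TiCl4, N-methylmorpholine, THF, 0 °C to rt
Reagents that add atoms: none
Why: Knoevenagel condensation of a ketone with a phosphonoacetate promoted by TiCl4 and a tertiary amine; TiCl4 is moderated as its THF/amine complex, which should leave the isopropenyl group alone, and the alkene geometry of 11 is irrelevant because C7 becomes sp3 in step 8.

Step 8
Reactants: 11 methyl 2-(dimethoxyphosphoryl)-2-[(3R,4R)-4-ethenyl-4-methyl-3-(prop-1-en-2-yl)cyclohexylidene]acetate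
Product: 12 methyl 2-(dimethoxyphosphoryl)-2-[(1S,3R,4R)-4-ethenyl-4-methyl-3-(prop-1-en-2-yl)cyclohexyl]acetate (both epimers at the phosphonate carbon)
Conditions: NaBH4, MeOH–THF, 0 °C; aq. NH4Cl
Reagents that add atoms: none
Why: Conjugate addition of hydride to the doubly activated exocyclic alkene; the small borohydride should attack ring C4 along the axial direction, as small nucleophiles do on cyclohexanones and cyclohexylidene malonate-type acceptors, which leaves the chain equatorial and cis to the isopropenyl group (4S in the atom numbering). The phosphonate-stabilised carbanion formed protects the ester from further reduction, and the configuration at C7 is erased again in step 9.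

Step 9
Reactants: 12 methyl 2-(dimethoxyphosphoryl)-2-[(1S,3R,4R)-4-ethenyl-4-methyl-3-(prop-1-en-2-yl)cyclohexyl]acetate; 13 acetaldehyde
Product: 14 methyl 2-[(1S,3R,4R)-4-ethenyl-4-methyl-3-(prop-1-en-2-yl)cyclohexyl]but-2-enoate (E/Z mixture)
Conditions: NaH, THF, 0 °C; then MeCHO (excess), 0 °C to rt
Reagents that add atoms: none
Why: Horner–Wadsworth–Emmons olefination of the α-branched phosphonate with a small, reactive aldehyde makes C7=C8; both alkene isomers are usable because step 10 converts them into the same dienolate.

Step 10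
Reactants: 14 methyl 2-[(1S,3R,4R)-4-ethenyl-4-methyl-3-(prop-1-en-2-yl)cyclohexyl]but-2-enoate
Product: 16 {1-methoxy-2-[(1S,3R,4R)-4-ethenyl-4-methyl-3-(prop-1-en-2-yl)cyclohexyl]buta-1,3-dienyl}oxy(trimethyl)silane (ketene acetal isomers), via lithium dienolate 15 (not isolated)
Conditions: LiN(i-Pr)2, THF–DMPU, −78 °C; Me3SiCl, −78 to 0 °C; non-aqueous work-up
Reagents that add atoms: chlorotrimethylsilane, C[Si](C)(C)Cl
Why: γ-Deprotonation of the α-substituted crotonate at C9 gives the fully conjugated lithium dienolate 15, and O-silylation in the presence of DMPU gives the silyl ketene acetal; the C4 hydrogen is not activated and stays untouched.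

Step 11
Reactants: 17 methyl 2-hydroxy-2-methylpropanoate
Product: 18 methyl 2-methyl-2-(triethylsilyloxy)propanoate
Conditions: Et3SiOTf, 2,6-lutidine, CH2Cl2, 0 °C
Reagents that add atoms: triethylsilyl trifluoromethanesulfonate, CC[Si](CC)(CC)OS(=O)(=O)C(F)(F)F
Why: Silyl ether formation on the hindered tertiary hydroxyl needs the silyl triflate with a non-nucleophilic pyridine base.

Step 12
Reactants: 18 methyl 2-methyl-2-(triethylsilyloxy)propanoate
Product: 19 2-methyl-2-(triethylsilyloxy)propanal
Conditions: i-Bu2AlH (1.1 equiv), CH2Cl2, −78 °C; MeOH, then aq. potassium sodium tartrate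
Reagents that add atoms: none
Why: Partial reduction of the ester at low temperature; the α-silyloxy group stabilises the tetrahedral aluminium hemiacetal until work-up, and the aldehyde formed has no α-hydrogen and cannot enolise.

Step 13
Reactants: 16 {1-methoxy-2-[(1S,3R,4R)-4-ethenyl-4-methyl-3-(prop-1-en-2-yl)cyclohexyl]buta-1,3-dienyl}oxy(trimethyl)silane; 19 2-methyl-2-(triethylsilyloxy)propanal
Product: 21 (6S)-3-[(1S,3R,4R)-4-ethenyl-4-methyl-3-(prop-1-en-2-yl)cyclohexyl]-6-[2-(triethylsilyloxy)propan-2-yl]-5,6-dihydro-2H-pyran-2-one, via copper aldolate 20 (not isolated)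
Conditions: Cu(OTf)2 (10 mol%), (S)-Tol-BINAP (11 mol%), Bu4N[Ph3SiF2] (20 mol%), 16 (1.5 equiv), THF, 0 °C to rt; aq. NH4Cl
Reagents that add atoms: none
Why: Divalent copper triflate, the bisphosphine and the fluoride source give, after reduction by the dienolate, a monovalent copper fluoride complex that takes the silyl group from 16 and forms a chiral copper dienolate. This adds through its γ-carbon C9 to aldehyde 19 and makes C9–C10; the α-carbon C7 is shielded by the cyclohexyl group and the aldehyde is neopentyl-like, so γ-attack is expected. Reaction through the cisoid dienolate, which the bulky C7 substituent should make competitive with the transoid one as it is for α-methyl dienolates, gives the Z-aldolate 20. Its alkoxide closes onto the ester carbon C12 by 6-exo-trig acyl substitution and expels methoxide, which is silylated by the next molecule of 16 and so regenerates the copper dienolate. C10 is set by the bisphosphine on copper (catalyst control of the aldehyde face); the ring stereocentres are four or more bonds away and should not interfere. The closest known reaction is the copper fluoride–Tol-BINAP vinylogous Mukaiyama aldol of α-alkyl silyl dienolates with aldehydes that gives 3-alkyl-5,6-dihydropyran-2-ones directly. The step needs γ over α attack, one aldehyde face and the Z-alkene: the first is secured by the substitution at C7, the second by the ligand, and the third by ring closure, since an aldolate from the transoid path cannot lactonise and is removed as an open-chain ester. Aldehyde 19 has no α-hydrogen, so enolisation does not compete.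

Step 14
Reactants: 21 (6S)-3-[(1S,3R,4R)-4-ethenyl-4-methyl-3-(prop-1-en-2-yl)cyclohexyl]-6-[2-(triethylsilyloxy)propan-2-yl]-5,6-dihydro-2H-pyran-2-one
Product: 23 (2Z,5S)-2-[(1S,3R,4R)-4-ethenyl-4-methyl-3-(prop-1-en-2-yl)cyclohexyl]-6-methyl-6-(triethylsilyloxy)hept-2-ene-1,5-diol, via lactol 22 (not isolated)
Conditions: i-Bu2AlH (4 equiv), CH2Cl2, −78 to 0 °C; aq. potassium sodium tartrate
Reagents that add atoms: none
Why: 1,2-Reduction of the unsaturated lactone goes through lactol 22 (as its aluminate), which opens and is reduced again on warming to the allylic diol; the alkene is not touched, so the Z-geometry fixed by the ring is kept, and the isolated alkenes and the silyl ether are inert.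

Step 15
Reactants: 23 (2Z,5S)-2-[(1S,3R,4R)-4-ethenyl-4-methyl-3-(prop-1-en-2-yl)cyclohexyl]-6-methyl-6-(triethylsilyloxy)hept-2-ene-1,5-diol
Product: 24 [(2Z,5S)-2-[(1S,3R,4R)-4-ethenyl-4-methyl-3-(prop-1-en-2-yl)cyclohexyl]-5-hydroxy-6-methyl-6-(triethylsilyloxy)hept-2-en-1-yl] acetate
Conditions: Ac2O (1.1 equiv), 2,4,6-collidine, CH2Cl2, −20 to 0 °C
Reagents that add atoms: acetic anhydride, CC(=O)OC(C)=O
Why: Selective acylation: the primary allylic hydroxyl at C12 should react much faster than the C10 hydroxyl, which is secondary and sits next to the fully substituted, silyloxy-bearing C11.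

Step 16
Reactants: 24 [(2Z,5S)-2-[(1S,3R,4R)-4-ethenyl-4-methyl-3-(prop-1-en-2-yl)cyclohexyl]-5-hydroxy-6-methyl-6-(triethylsilyloxy)hept-2-en-1-yl] acetate
Product: 25 [(2Z,5S)-2-[(1S,3R,4R)-4-ethenyl-4-methyl-3-(prop-1-en-2-yl)cyclohexyl]-5,6-dihydroxy-6-methylhept-2-en-1-yl] acetate
Conditions: HF·pyridine, pyridine, THF, 0 °C to rt
Reagents that add atoms: none
Why: Buffered fluoride cleaves the triethylsilyl ether (desilylation) under conditions neither basic enough to hydrolyse or shift the acetate nor acidic enough to ionise the allylic ester or protonate the 1,5-diene.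

## Compound list

1 | but-3-en-2-one | CC(=O)C=C | starting material
2 | (buta-1,3-dien-2-yloxy)tri(propan-2-yl)silane | C=CC(=C)O[Si](C(C)C)(C(C)C)C(C)C | intermediate
3 | ethyl (E)-3-methyl-4-oxobut-2-enoate | CCOC(=O)/C=C(\C)C=O | starting material
4 | ethyl (1S,2S)-2-formyl-2-methyl-5-{[tri(propan-2-yl)silyl]oxy}cyclohex-4-ene-1-carboxylate | O=C[C@@]1(C)CC=C(O[Si](C(C)C)(C(C)C)C(C)C)C[C@@H]1C(=O)OCC | intermediate
5 | ethyl (1S,2R)-2-ethenyl-2-methyl-5-{[tri(propan-2-yl)silyl]oxy}cyclohex-4-ene-1-carboxylate | C=C[C@@]1(C)CC=C(O[Si](C(C)C)(C(C)C)C(C)C)C[C@@H]1C(=O)OCC | intermediate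
6 | 1-[(1S,2R)-2-ethenyl-2-methyl-5-{[tri(propan-2-yl)silyl]oxy}cyclohex-4-en-1-yl]ethan-1-one | C=C[C@@]1(C)CC=C(O[Si](C(C)C)(C(C)C)C(C)C)C[C@@H]1C(C)=O | intermediate
7 | 2-[(1S,2R)-2-ethenyl-2-methyl-5-{[tri(propan-2-yl)silyl]oxy}cyclohex-4-en-1-yl]propan-2-ol | C=C[C@@]1(C)CC=C(O[Si](C(C)C)(C(C)C)C(C)C)C[C@@H]1C(C)(C)O | intermediate
8 | {[(4R,5R)-4-ethenyl-4-methyl-5-(prop-1-en-2-yl)cyclohex-1-en-1-yl]oxy}tri(propan-2-yl)silane | C=C[C@@]1(C)CC=C(O[Si](C(C)C)(C(C)C)C(C)C)C[C@@H]1C(=C)C | intermediate
9 | (3R,4R)-4-ethenyl-4-methyl-3-(prop-1-en-2-yl)cyclohexan-1-one | C=C[C@@]1(C)CCC(=O)C[C@@H]1C(=C)C | intermediate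
10 | trimethyl phosphonoacetate | COC(=O)CP(=O)(OC)OC | starting material
11 | methyl 2-(dimethoxyphosphoryl)-2-[(3R,4R)-4-ethenyl-4-methyl-3-(prop-1-en-2-yl)cyclohexylidene]acetate (E/Z mixture) | C=C[C@@]1(C)CCC(=C(C(=O)OC)P(=O)(OC)OC)C[C@@H]1C(=C)C | intermediate
12 | methyl 2-(dimethoxyphosphoryl)-2-[(1S,3R,4R)-4-ethenyl-4-methyl-3-(prop-1-en-2-yl)cyclohexyl]acetate (epimers at the phosphonate carbon) | C=C[C@@]1(C)CC[C@H](C(C(=O)OC)P(=O)(OC)OC)C[C@@H]1C(=C)C | intermediate
13 | acetaldehyde | CC=O | starting material
14 | methyl 2-[(1S,3R,4R)-4-ethenyl-4-methyl-3-(prop-1-en-2-yl)cyclohexyl]but-2-enoate (E/Z mixture) | C=C[C@@]1(C)CC[C@H](C(=CC)C(=O)OC)C[C@@H]1C(=C)C | intermediate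
15 | lithium 1-methoxy-2-[(1S,3R,4R)-4-ethenyl-4-methyl-3-(prop-1-en-2-yl)cyclohexyl]buta-1,3-dien-1-olate | C=C[C@@]1(C)CC[C@H](C(C=C)=C(OC)[O-])C[C@@H]1C(=C)C.[Li+] | intermediate
16 | {1-methoxy-2-[(1S,3R,4R)-4-ethenyl-4-methyl-3-(prop-1-en-2-yl)cyclohexyl]buta-1,3-dienyl}oxy(trimethyl)silane | C=C[C@@]1(C)CC[C@H](C(C=C)=C(OC)O[Si](C)(C)C)C[C@@H]1C(=C)C | intermediate
17 | methyl 2-hydroxy-2-methylpropanoate | CC(C)(O)C(=O)OC | starting material
18 | methyl 2-methyl-2-(triethylsilyloxy)propanoate | COC(=O)C(C)(C)O[Si](CC)(CC)CC | intermediate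
19 | 2-methyl-2-(triethylsilyloxy)propanal | CC(C)(O[Si](CC)(CC)CC)C=O | intermediate
20 | monovalent copper alkoxide of methyl (2Z,5S)-2-[(1S,3R,4R)-4-ethenyl-4-methyl-3-(prop-1-en-2-yl)cyclohexyl]-5-hydroxy-6-methyl-6-(triethylsilyloxy)hept-2-enoate (bisphosphine not drawn) | C=C[C@@]1(C)CC[C@H](/C(=C/C[C@H]([O-])C(C)(C)O[Si](CC)(CC)CC)C(=O)OC)C[C@@H]1C(=C)C.[Cu+] | intermediate
21 | (6S)-3-[(1S,3R,4R)-4-ethenyl-4-methyl-3-(prop-1-en-2-yl)cyclohexyl]-6-[2-(triethylsilyloxy)propan-2-yl]-5,6-dihydro-2H-pyran-2-one | C=C[C@@]1(C)CC[C@H](C2=CC[C@H](OC2=O)C(C)(C)O[Si](CC)(CC)CC)C[C@@H]1C(=C)C | intermediate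
22 | (6S)-3-[(1S,3R,4R)-4-ethenyl-4-methyl-3-(prop-1-en-2-yl)cyclohexyl]-6-[2-(triethylsilyloxy)propan-2-yl]-5,6-dihydro-2H-pyran-2-ol (anomers) | C=C[C@@]1(C)CC[C@H](C2=CC[C@H](OC2O)C(C)(C)O[Si](CC)(CC)CC)C[C@@H]1C(=C)C | intermediate
23 | (2Z,5S)-2-[(1S,3R,4R)-4-ethenyl-4-methyl-3-(prop-1-en-2-yl)cyclohexyl]-6-methyl-6-(triethylsilyloxy)hept-2-ene-1,5-diol | C=C[C@@]1(C)CC[C@H](/C(=C/C[C@H](O)C(C)(C)O[Si](CC)(CC)CC)CO)C[C@@H]1C(=C)C | intermediate
24 | [(2Z,5S)-2-[(1S,3R,4R)-4-ethenyl-4-methyl-3-(prop-1-en-2-yl)cyclohexyl]-5-hydroxy-6-methyl-6-(triethylsilyloxy)hept-2-en-1-yl] acetate | C=C[C@@]1(C)CC[C@H](/C(=C/C[C@H](O)C(C)(C)O[Si](CC)(CC)CC)COC(C)=O)C[C@@H]1C(=C)C | intermediate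
25 | [(2Z,5S)-2-[(1S,3R,4R)-4-ethenyl-4-methyl-3-(prop-1-en-2-yl)cyclohexyl]-5,6-dihydroxy-6-methylhept-2-en-1-yl] acetate | C=C[C@@]1(C)CC[C@H](/C(=C/C[C@H](O)C(C)(C)O)COC(C)=O)C[C@@H]1C(=C)C | target

## Step count and least certain steps

Total: 16 steps. Longest linear sequence: 14 steps (steps 1 to 10 and 13 to 16); steps 11 and 12 are the two-step branch to 19.

Step 13 (key step). Three things may go wrong. The dienolate may react largely through the transoid conformer, so that material is diverted to an open-chain ester that cannot lactonise. Face selectivity may be poor with a neopentyl-like aldehyde. The triethylsilyl group may shift from O11 to the new alkoxide at C10 before ring closure. The fallback sets out from 19 and 12 and comes back at 21. Allylboration of 19 with B-allyldiisopinocampheylborane of the antipode that gives the S-carbinol should give (3S)-2-methyl-2-(triethylsilyloxy)hex-5-en-3-ol F1. Olefination of 12 with aqueous formaldehyde and K2CO3 should give methyl 2-[(1S,3R,4R)-4-ethenyl-4-methyl-3-(prop-1-en-2-yl)cyclohexyl]prop-2-enoate F2, and LiOH should hydrolyse it to 2-[(1S,3R,4R)-4-ethenyl-4-methyl-3-(prop-1-en-2-yl)cyclohexyl]prop-2-enoic acid F3. Yamaguchi esterification of F3 with F1 should give (3S)-2-methyl-2-(triethylsilyloxy)hex-5-en-3-yl 2-[(1S,3R,4R)-4-ethenyl-4-methyl-3-(prop-1-en-2-yl)cyclohexyl]prop-2-enoate F4. Ring-closing metathesis of F4 with the second-generation Grubbs catalyst (H2IMes)(PCy3)Cl2Ru=CHPh in warm toluene should then close the same dihydropyranone 21. The ring vinyl and isopropenyl groups are hindered and cannot form a favourable ring, so they should not interfere.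

Step 8. Facial selectivity at C4 may be poor if hydride attacks partly from the equatorial side, giving the axial chain. The fallback sets C4 by equilibration; it sets out from 9 and comes back at 14. Reductive cyanation of 9 with TosMIC and t-BuOK should give (3R,4R)-4-ethenyl-4-methyl-3-(prop-1-en-2-yl)cyclohexane-1-carbonitrile F5 as both C1 epimers. EtMgBr with catalytic CuBr, then aqueous acid and NaOMe/MeOH equilibration, should give the equatorial ketone 1-[(1S,3R,4R)-4-ethenyl-4-methyl-3-(prop-1-en-2-yl)cyclohexyl]propan-1-one F6. Kinetic enolisation on the ethyl side with KN(SiMe3)2 and trapping with PhNTf2 should give 1-[(1S,3R,4R)-4-ethenyl-4-methyl-3-(prop-1-en-2-yl)cyclohexyl]prop-1-en-1-yl trifluoromethanesulfonate F7. Methoxycarbonylation of F7 (Pd(OAc)2, PPh3, CO, MeOH, Et3N) should give 14.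

Step 7. The Lewis acid may engage the isopropenyl group (cyclisation onto the activated carbonyl), the condensation may be slow, or the product alkene may drift into the ring. The fallback avoids TiCl4; it sets out from 9 and comes back at 14. Horner–Wadsworth–Emmons reaction of 9 with the sodium salt of 10 should give methyl 2-[(3R,4R)-4-ethenyl-4-methyl-3-(prop-1-en-2-yl)cyclohexylidene]acetate F8. Reduction with Mg in MeOH should give methyl 2-[(1S,3R,4R)-4-ethenyl-4-methyl-3-(prop-1-en-2-yl)cyclohexyl]acetate F9 together with its C1 epimer, which must be separated; the facial outcome of this reduction is uncertain, which is why it is only the reserve. Aldol addition of the lithium enolate of F9 to 13 should give methyl 2-[(1S,3R,4R)-4-ethenyl-4-methyl-3-(prop-1-en-2-yl)cyclohexyl]-3-hydroxybutanoate F10. Mesylation and elimination with DBU should give 14.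

Step 2. The catalyst may bind the ester as well as the formyl group, which would erode regio- or enantioselectivity. The fallback separates the enantiomers instead; it sets out from 2 and 3 and comes back at 4. Cycloaddition promoted by Me2AlCl should give racemic ethyl (1RS,2RS)-2-formyl-2-methyl-5-{[tri(propan-2-yl)silyl]oxy}cyclohex-4-ene-1-carboxylate F11, the relative configuration being fixed by the dienophile geometry. Condensation with (1R,2R)-N,N'-dimethyl-1,2-diphenylethane-1,2-diamine should give two diastereomeric aminals. After chromatography, ethyl (1S,2S)-2-[(4R,5R)-1,3-dimethyl-4,5-diphenylimidazolidin-2-yl]-2-methyl-5-{[tri(propan-2-yl)silyl]oxy}cyclohex-4-ene-1-carboxylate F12 is hydrolysed with cold dilute aqueous acid to 4.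

Step 5. Elimination may go partly toward the ring (tetrasubstituted alkene), or the tertiary sulfamate may ionise. The fallback makes the isopropenyl group by methylenation; it sets out from 5 and comes back at 8. MeNH(OMe)·HCl and i-PrMgCl should convert 5 into (1S,2R)-2-ethenyl-N-methoxy-N,2-dimethyl-5-{[tri(propan-2-yl)silyl]oxy}cyclohex-4-ene-1-carboxamide F13. MeMgBr then gives ketone 6, isolated this time, and the non-basic Petasis methylenation with Cp2TiMe2 in warm toluene should give 8 without epimerising the α-carbon.

## Further compounds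

F1 | step 13 | (3S)-2-methyl-2-(triethylsilyloxy)hex-5-en-3-ol | C=CC[C@H](O)C(C)(C)O[Si](CC)(CC)CC
F2 | step 13 | methyl 2-[(1S,3R,4R)-4-ethenyl-4-methyl-3-(prop-1-en-2-yl)cyclohexyl]prop-2-enoate | C=C[C@@]1(C)CC[C@H](C(=C)C(=O)OC)C[C@@H]1C(=C)C
F3 | step 13 | 2-[(1S,3R,4R)-4-ethenyl-4-methyl-3-(prop-1-en-2-yl)cyclohexyl]prop-2-enoic acid | C=C[C@@]1(C)CC[C@H](C(=C)C(=O)O)C[C@@H]1C(=C)C
F4 | step 13 | (3S)-2-methyl-2-(triethylsilyloxy)hex-5-en-3-yl 2-[(1S,3R,4R)-4-ethenyl-4-methyl-3-(prop-1-en-2-yl)cyclohexyl]prop-2-enoate | C=C[C@@]1(C)CC[C@H](C(=C)C(=O)O[C@@H](CC=C)C(C)(C)O[Si](CC)(CC)CC)C[C@@H]1C(=C)C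
F5 | step 8 | (3R,4R)-4-ethenyl-4-methyl-3-(prop-1-en-2-yl)cyclohexane-1-carbonitrile (C1 epimers) | C=C[C@@]1(C)CCC(C#N)C[C@@H]1C(=C)C
F6 | step 8 | 1-[(1S,3R,4R)-4-ethenyl-4-methyl-3-(prop-1-en-2-yl)cyclohexyl]propan-1-one | C=C[C@@]1(C)CC[C@H](C(=O)CC)C[C@@H]1C(=C)C
F7 | step 8 | 1-[(1S,3R,4R)-4-ethenyl-4-methyl-3-(prop-1-en-2-yl)cyclohexyl]prop-1-en-1-yl trifluoromethanesulfonate (E/Z mixture) | C=C[C@@]1(C)CC[C@H](C(=CC)OS(=O)(=O)C(F)(F)F)C[C@@H]1C(=C)C
F8 | step 7 | methyl 2-[(3R,4R)-4-ethenyl-4-methyl-3-(prop-1-en-2-yl)cyclohexylidene]acetate (E/Z mixture) | C=C[C@@]1(C)CCC(=CC(=O)OC)C[C@@H]1C(=C)C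
F9 | step 7 | methyl 2-[(1S,3R,4R)-4-ethenyl-4-methyl-3-(prop-1-en-2-yl)cyclohexyl]acetate | C=C[C@@]1(C)CC[C@H](CC(=O)OC)C[C@@H]1C(=C)C
F10 | step 7 | methyl 2-[(1S,3R,4R)-4-ethenyl-4-methyl-3-(prop-1-en-2-yl)cyclohexyl]-3-hydroxybutanoate (diastereomers in the chain) | C=C[C@@]1(C)CC[C@H](C(C(C)O)C(=O)OC)C[C@@H]1C(=C)C
F11 | step 2 | racemic ethyl (1RS,2RS)-2-formyl-2-methyl-5-{[tri(propan-2-yl)silyl]oxy}cyclohex-4-ene-1-carboxylate (one enantiomer drawn) | O=C[C@@]1(C)CC=C(O[Si](C(C)C)(C(C)C)C(C)C)C[C@@H]1C(=O)OCC
F12 | step 2 | ethyl (1S,2S)-2-[(4R,5R)-1,3-dimethyl-4,5-diphenylimidazolidin-2-yl]-2-methyl-5-{[tri(propan-2-yl)silyl]oxy}cyclohex-4-ene-1-carboxylate | CN1[C@H](c2ccccc2)[C@@H](c2ccccc2)N(C)C1[C@@]3(C)CC=C(O[Si](C(C)C)(C(C)C)C(C)C)C[C@@H]3C(=O)OCC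
F13 | step 5 | (1S,2R)-2-ethenyl-N-methoxy-N,2-dimethyl-5-{[tri(propan-2-yl)silyl]oxy}cyclohex-4-ene-1-carboxamide | C=C[C@@]1(C)CC=C(O[Si](C(C)C)(C(C)C)C(C)C)C[C@@H]1C(=O)N(C)OC
A1 | alternative 1 | ethyl (1S,2S)-2-formyl-2-methyl-5-{[tri(propan-2-yl)silyl]oxy}cyclohex-4-ene-1-carboxylate | O=C[C@@]1(C)CC=C(O[Si](C(C)C)(C(C)C)C(C)C)C[C@@H]1C(=O)OCC
A2 | alternative 2 | ethyl (3R,4R)-4-ethenyl-1-{2-[(4-methoxyphenyl)methoxy]acetyl}-4-methyl-3-(prop-1-en-2-yl)cyclohexane-1-carboxylate | C=C[C@@]1(C)CCC(C(=O)OCC)(C(=O)COCc2ccc(OC)cc2)C[C@@H]1C(=C)C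
A3 | alternative 2 | (3R,4R)-3-(2-iodoethyl)-4-(iodomethyl)-3,5-dimethylhexa-1,5-diene | C=C[C@@]([C@H](CI)C(=C)C)(C)CCI
A4 | alternative 2 | ethyl 4-[(4-methoxyphenyl)methoxy]-3-oxobutanoate | CCOC(=O)CC(=O)COCc1ccc(OC)cc1
A5 | alternative 3 | methyl (1S,3R,4R)-4-ethenyl-4-methyl-3-(prop-1-en-2-yl)cyclohexane-1-carboxylate | C=C[C@@]1(C)CC[C@H](C(=O)OC)C[C@@H]1C(=C)C
A6 | alternative 3 | methyl (1S,3E,7E)-4,8-dimethylcyclodeca-3,7-diene-1-carboxylate | COC(=O)[C@@H]1C/C=C(\C)CC/C=C(\C)CC1
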